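**Retrosynthetic overview**
- The target comes from a 6,7,13-triol by acetylation of the unhindered equatorial C7–OH. The C13 carbinol comes from Sharpless epoxidation and reductive epoxide opening of an (E)-allylic alcohol made by alkyne carboalumination.
- The 6,7-cis-diol comes from OsO4 dihydroxylation of a ring-B 5(10),6-diene, anti to the C8 methyl.
- Ring A is closed last at C1–C10 by an intramolecular B-alkyl Suzuki coupling of a dienyl triflate. Its quaternary C4 comes from an acetone aldol condensation and conjugate allylation at C5.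
- The C9 quaternary centre comes from reductive methylation of an alkylidene ketone. The key C9–C11 bond comes from a copper-catalysed asymmetric conjugate methylation of cyclohex-2-en-1-one whose zinc enolate is captured in an intermolecular aldol addition by 3-(PMB-oxy)propanal.
- Ring order: ring B (from cyclohexenone) first, ring A second, side chain finished last.

Atom labels C1–C20 follow halimane numbering: ring A is C1–C5 and C10, ring B is C5–C10, the side chain is C11–C15, C16 is the methyl on C13, C17 is on C8, C18/C19 are on C4, and C20 is on C9. PMB = 4-methoxybenzyl, TBS = tert-butyldimethylsilyl, Ms = methanesulfonyl, Tf = trifluoromethanesulfonyl. L* = (R,S,S)-N,N-bis(1-phenylethyl)dinaphtho[2,1-d:1′,2′-f][1,3,2]dioxaphosphepin-4-amine.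

Assumption: L* is the ligand enantiomer that gives the (3R)-methyl adduct (its (S,R,R) antipode being the one that gives (S)-3-alkylcyclohexanones); L*, ZnMe2, 9-BBN and the diazophosphonate of step 16 are bought.

**Step 1**
Reactants: 1 propane-1,3-diol
Product: 2 3-[(4-methoxybenzyl)oxy]propan-1-ol
Conditions: NaH (1 equiv), 4-methoxybenzyl chloride (1 equiv), Bu4NI (cat.), THF/DMF, 0 °C to rt, diol in 3-fold excess
Reagents that add atoms: 4-methoxybenzyl chloride COc1ccc(CCl)cc1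
Why: Williamson ether synthesis, with excess diol holding the reaction at mono-alkylation.

**Step 2**
Reactants: 2 3-[(4-methoxybenzyl)oxy]propan-1-ol
Product: 3 3-[(4-methoxybenzyl)oxy]propanal
Conditions: Dess–Martin periodinane, CH2Cl2, 0 °C to rt
Reagents that add atoms: none
Why: Dess–Martin oxidation stops at the aldehyde under neutral conditions, so the β-PMB-oxy group is not eliminated.

**Step 3**
Reactants: 4 cyclohex-2-en-1-one; 3 3-[(4-methoxybenzyl)oxy]propanal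
Product: 6 (2R,3R)-2-{1-hydroxy-3-[(4-methoxybenzyl)oxy]propyl}-3-methylcyclohexan-1-one (both carbinol epimers), via zinc enolate 5 (not isolated)
Conditions: Cu(OTf)2 (2 mol %), L* (4 mol %), ZnMe2 (1.5 equiv), toluene, −30 °C; then 3, −30 to 0 °C
Reagents that add atoms: dimethylzinc C[Zn]C
Why: Copper-catalysed asymmetric conjugate addition sets C8 (R, ligand control), and the zinc enolate then undergoes an intermolecular aldol addition to 3 anti to the new methyl group, forming the C9–C11 bond.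

**Step 4**
Reactants: 6 (2R,3R)-2-{1-hydroxy-3-[(4-methoxybenzyl)oxy]propyl}-3-methylcyclohexan-1-one
Product: 8 (2E,3R)-2-{3-[(4-methoxybenzyl)oxy]propylidene}-3-methylcyclohexan-1-one, via mesylate 7 (not isolated)
Conditions: MsCl, Et3N, CH2Cl2, 0 °C; then DBU, 0 °C, 30 min
Reagents that add atoms: none
Why: Mesylation and E1cB elimination complete the aldol condensation and converge both carbinol epimers on the (E)-alkylidene ketone, while the non-acidic C8–H is untouched.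

**Step 5**
Reactants: 8 (2E,3R)-2-{3-[(4-methoxybenzyl)oxy]propylidene}-3-methylcyclohexan-1-one
Product: 10 (2R,3R)-2-{3-[(4-methoxybenzyl)oxy]propyl}-2,3-dimethylcyclohexan-1-one, via lithium enolate 9 (not isolated)
Conditions: LiBH(s-Bu)3, THF, −78 °C; then MeI, DMPU, −78 to 0 °C
Reagents that add atoms: iodomethane CI
Why: Conjugate hydride reduction gives the tetrasubstituted enolate regiospecifically, and enolate alkylation by MeI occurs anti to the C8 methyl, so C20 is trans to C17 and the side chain cis (C9 = R).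

**Step 6**
Reactants: 10 (2R,3R)-2-{3-[(4-methoxybenzyl)oxy]propyl}-2,3-dimethylcyclohexan-1-one
Product: 12 (2R,3R)-6-(2-hydroxypropan-2-yl)-2-{3-[(4-methoxybenzyl)oxy]propyl}-2,3-dimethylcyclohexan-1-one (both C6 epimers), via lithium enolate 11 (not isolated)
Conditions: LiN(i-Pr)2, THF, −78 °C; then acetone, −78 °C
Reagents that add atoms: acetone CC(C)=O
Why: Only C5 can be enolised because C9 is quaternary, and the aldol addition to acetone brings in C4 with both its methyl groups (the new centre is erased in step 7).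

**Step 7**
Reactants: 12 (2R,3R)-6-(2-hydroxypropan-2-yl)-2-{3-[(4-methoxybenzyl)oxy]propyl}-2,3-dimethylcyclohexan-1-one
Product: 14 (2R,3R)-2-{3-[(4-methoxybenzyl)oxy]propyl}-2,3-dimethyl-6-(propan-2-ylidene)cyclohexan-1-one, via mesylate 13 (not isolated)
Conditions: MsCl, Et3N, CH2Cl2, 0 °C to rt; then DBU, rt
Reagents that add atoms: none
Why: E1cB dehydration through the acidic C5–H gives the conjugated isopropylidene ketone, a pulegone-type enone.

**Step 8**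
Reactants: 14 (2R,3R)-2-{3-[(4-methoxybenzyl)oxy]propyl}-2,3-dimethyl-6-(propan-2-ylidene)cyclohexan-1-one
Product: 15 {[(5R,6R)-6-{3-[(4-methoxybenzyl)oxy]propyl}-5,6-dimethyl-2-(2-methylpent-4-en-2-yl)cyclohex-1-en-1-yl]oxy}(trimethyl)silane
Conditions: CH2=CHCH2MgBr + CuBr·SMe2 (1:1), THF, −78 °C; then Me3SiCl and 14, −78 °C
Reagents that add atoms: allylmagnesium bromide C=CC[Mg]Br; chlorotrimethylsilane C[Si](C)(C)Cl
Why: Me3SiCl-accelerated conjugate addition of allylcopper to the exocyclic enone builds the quaternary C4 and traps the regiodefined C10=C5 enolate as its silyl ether.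

**Step 9**
Reactants: 15 {[(5R,6R)-6-{3-[(4-methoxybenzyl)oxy]propyl}-5,6-dimethyl-2-(2-methylpent-4-en-2-yl)cyclohex-1-en-1-yl]oxy}(trimethyl)silane
Product: 16 (5R,6R)-6-{3-[(4-methoxybenzyl)oxy]propyl}-5,6-dimethyl-2-(2-methylpent-4-en-2-yl)cyclohex-2-en-1-one
Conditions: Pd(OAc)2 (1.1 equiv), MeCN, rt
Reagents that add atoms: none
Why: Saegusa–Ito oxidation, in which the palladium enolate can only lose a C6 hydrogen because C4 is quaternary, gives the C5=C6 enone.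

**Step 10**
Reactants: 16 (5R,6R)-6-{3-[(4-methoxybenzyl)oxy]propyl}-5,6-dimethyl-2-(2-methylpent-4-en-2-yl)cyclohex-2-en-1-one
Product: 18 (5R,6R)-6-{3-[(4-methoxybenzyl)oxy]propyl}-5,6-dimethyl-2-(2-methylpent-4-en-2-yl)cyclohexa-1,3-dien-1-yl trifluoromethanesulfonate, via potassium dienolate 17 (not isolated)
Conditions: KN(SiMe3)2, THF, −78 °C; then PhNTf2, −78 to 0 °C
Reagents that add atoms: N-phenylbis(trifluoromethanesulfonimide) O=S(=O)(N(c1ccccc1)S(=O)(=O)C(F)(F)F)C(F)(F)F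
Why: With no α′-hydrogen (C9 is quaternary) the base can only remove the γ-hydrogen at C7, and O-triflation of the extended enolate gives the C10 dienyl triflate with the C5=C10 and C6=C7 bonds in place.

**Step 11**
Reactants: 18 (5R,6R)-6-{3-[(4-methoxybenzyl)oxy]propyl}-5,6-dimethyl-2-(2-methylpent-4-en-2-yl)cyclohexa-1,3-dien-1-yl trifluoromethanesulfonate
Product: 20 (1R,2R)-1-{3-[(4-methoxybenzyl)oxy]propyl}-1,2,5,5-tetramethyl-1,2,5,6,7,8-hexahydronaphthalene, via B-alkyl-9-BBN adduct 19 (not isolated)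
Conditions: 9-BBN, THF, 0 °C to rt; then Pd(dppf)Cl2 (10 mol %), Cs2CO3, DMF/H2O, 60 °C
Reagents that add atoms: none
Why: Anti-Markovnikov hydroboration of the terminal alkene followed by intramolecular B-alkyl Suzuki–Miyaura coupling with the cis-disposed triflate closes ring A through the C1–C10 bond.

**Step 12**
Reactants: 20 (1R,2R)-1-{3-[(4-methoxybenzyl)oxy]propyl}-1,2,5,5-tetramethyl-1,2,5,6,7,8-hexahydronaphthalene
Product: 21 (1S,2R,3S,4R)-4-{3-[(4-methoxybenzyl)oxy]propyl}-3,4,8,8-tetramethyl-1,2,3,4,5,6,7,8-octahydronaphthalene-1,2-diol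
Conditions: OsO4 (2 mol %), N-methylmorpholine N-oxide, acetone/H2O, rt
Reagents that add atoms: N-methylmorpholine N-oxide C[N+]1([O-])CCOCC1; water O
Why: Upjohn syn-dihydroxylation takes the disubstituted C6=C7 bond (C5=C10 is tetrasubstituted between two quaternary carbons) from the face anti to the C8 methyl and the C9 side chain, setting C6 (S) and C7 (R) as the cis-diol.

**Step 13**
Reactants: 21 (1S,2R,3S,4R)-4-{3-[(4-methoxybenzyl)oxy]propyl}-3,4,8,8-tetramethyl-1,2,3,4,5,6,7,8-octahydronaphthalene-1,2-diol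
Product: 22 (1S,2R,3S,4R)-1,2-bis[(tert-butyldimethylsilyl)oxy]-4-{3-[(4-methoxybenzyl)oxy]propyl}-3,4,8,8-tetramethyl-1,2,3,4,5,6,7,8-octahydronaphthalene
Conditions: t-BuMe2SiOTf (3 equiv), 2,6-lutidine, CH2Cl2, 0 °C to rt
Reagents that add atoms: tert-butyldimethylsilyl trifluoromethanesulfonate CC(C)(C)[Si](C)(C)OS(=O)(=O)C(F)(F)F
Why: Silyl triflate is reactive enough to silylate both hydroxyls, including the hindered allylic C6–OH, giving fluoride-labile protection for the side-chain work.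

**Step 14**
Reactants: 22 (1S,2R,3S,4R)-1,2-bis[(tert-butyldimethylsilyl)oxy]-4-{3-[(4-methoxybenzyl)oxy]propyl}-3,4,8,8-tetramethyl-1,2,3,4,5,6,7,8-octahydronaphthalene
Product: 23 3-{(1R,2S,3R,4S)-3,4-bis[(tert-butyldimethylsilyl)oxy]-1,2,5,5-tetramethyl-1,2,3,4,5,6,7,8-octahydronaphthalen-1-yl}propan-1-ol
Conditions: DDQ (1.2 equiv), CH2Cl2/pH 7 buffer, 0 °C
Reagents that add atoms: none
Why: Oxidative PMB cleavage by DDQ is selective for the electron-rich benzyl ether and leaves the silyl ethers and the hindered alkene alone.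

**Step 15**
Reactants: 23 3-{(1R,2S,3R,4S)-3,4-bis[(tert-butyldimethylsilyl)oxy]-1,2,5,5-tetramethyl-1,2,3,4,5,6,7,8-octahydronaphthalen-1-yl}propan-1-ol
Product: 24 3-{(1R,2S,3R,4S)-3,4-bis[(tert-butyldimethylsilyl)oxy]-1,2,5,5-tetramethyl-1,2,3,4,5,6,7,8-octahydronaphthalen-1-yl}propanal
Conditions: Dess–Martin periodinane, CH2Cl2, rt
Reagents that add atoms: none
Why: Dess–Martin oxidation of the primary alcohol gives the C13 aldehyde without touching other groups.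

**Step 16**
Reactants: 24 3-{(1R,2S,3R,4S)-3,4-bis[(tert-butyldimethylsilyl)oxy]-1,2,5,5-tetramethyl-1,2,3,4,5,6,7,8-octahydronaphthalen-1-yl}propanal
Product: 25 (1S,2R,3S,4R)-4-(but-3-yn-1-yl)-1,2-bis[(tert-butyldimethylsilyl)oxy]-3,4,8,8-tetramethyl-1,2,3,4,5,6,7,8-octahydronaphthalene
Conditions: dimethyl (1-diazo-2-oxopropyl)phosphonate, K2CO3, MeOH, rt
Reagents that add atoms: dimethyl (1-diazo-2-oxopropyl)phosphonate COP(=O)(OC)C(=[N+]=[N-])C(C)=O
Why: Ohira–Bestmann (Seyferth–Gilbert) homologation converts the aldehyde into the terminal alkyne, adding C14.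

**Step 17**
Reactants: 25 (1S,2R,3S,4R)-4-(but-3-yn-1-yl)-1,2-bis[(tert-butyldimethylsilyl)oxy]-3,4,8,8-tetramethyl-1,2,3,4,5,6,7,8-octahydronaphthalene
Product: 27 (2E)-5-{(1R,2S,3R,4S)-3,4-bis[(tert-butyldimethylsilyl)oxy]-1,2,5,5-tetramethyl-1,2,3,4,5,6,7,8-octahydronaphthalen-1-yl}-3-methylpent-2-en-1-ol, via alkenylalane 26 (not isolated)
Conditions: AlMe3, Cp2ZrCl2 (25 mol %), CH2Cl2, 0 °C to rt; then n-BuLi, THF, −78 °C; (CH2O)n, to rt
Reagents that add atoms: trimethylaluminium C[Al](C)C; formaldehyde (as paraformaldehyde) C=O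
Why: Negishi zirconium-catalysed syn-carboalumination puts methyl on C13 and aluminium on C14, and the alanate adds to formaldehyde with retention to give the (E)-trisubstituted allylic alcohol.

**Step 18**
Reactants: 27 (2E)-5-{(1R,2S,3R,4S)-3,4-bis[(tert-butyldimethylsilyl)oxy]-1,2,5,5-tetramethyl-1,2,3,4,5,6,7,8-octahydronaphthalen-1-yl}-3-methylpent-2-en-1-ol
Product: 28 [(2S,3S)-3-(2-{(1R,2S,3R,4S)-3,4-bis[(tert-butyldimethylsilyl)oxy]-1,2,5,5-tetramethyl-1,2,3,4,5,6,7,8-octahydronaphthalen-1-yl}ethyl)-3-methyloxiran-2-yl]methanol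
Conditions: Ti(Oi-Pr)4 (10 mol %), L-(+)-diethyl tartrate (12 mol %), t-BuOOH, 4 Å molecular sieves, CH2Cl2, −20 °C
Reagents that add atoms: tert-butyl hydroperoxide CC(C)(C)OO
Why: Sharpless asymmetric epoxidation with L-(+)-tartrate gives the (2S,3S)-epoxy alcohol under reagent control, as for geraniol, fixing C13 as S.

**Step 19**
Reactants: 28 [(2S,3S)-3-(2-{(1R,2S,3R,4S)-3,4-bis[(tert-butyldimethylsilyl)oxy]-1,2,5,5-tetramethyl-1,2,3,4,5,6,7,8-octahydronaphthalen-1-yl}ethyl)-3-methyloxiran-2-yl]methanol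
Product: 29 (2R,3S)-3-(2-{(1R,2S,3R,4S)-3,4-bis[(tert-butyldimethylsilyl)oxy]-1,2,5,5-tetramethyl-1,2,3,4,5,6,7,8-octahydronaphthalen-1-yl}ethyl)-2-(iodomethyl)-3-methyloxirane
Conditions: PPh3, I2, imidazole, THF, 0 °C
Reagents that add atoms: iodine II
Why: Appel-type iodination is an SN2 displacement at the primary C15 and leaves the epoxide intact (the C14 descriptor changes by priority only).

**Step 20**
Reactants: 29 (2R,3S)-3-(2-{(1R,2S,3R,4S)-3,4-bis[(tert-butyldimethylsilyl)oxy]-1,2,5,5-tetramethyl-1,2,3,4,5,6,7,8-octahydronaphthalen-1-yl}ethyl)-2-(iodomethyl)-3-methyloxirane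
Product: 30 (3S)-5-{(1R,2S,3R,4S)-3,4-bis[(tert-butyldimethylsilyl)oxy]-1,2,5,5-tetramethyl-1,2,3,4,5,6,7,8-octahydronaphthalen-1-yl}-3-methylpent-1-en-3-ol
Conditions: Zn dust, EtOH, reflux
Reagents that add atoms: none
Why: Zinc insertion into the C–I bond and β-elimination open the epoxide to the vinyl carbinol (reductive epoxide fragmentation), and the C13–O bond is never broken, so C13 stays S.

**Step 21**
Reactants: 30 (3S)-5-{(1R,2S,3R,4S)-3,4-bis[(tert-butyldimethylsilyl)oxy]-1,2,5,5-tetramethyl-1,2,3,4,5,6,7,8-octahydronaphthalen-1-yl}-3-methylpent-1-en-3-ol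
Product: 31 (1S,2R,3S,4R)-4-[(3S)-3-hydroxy-3-methylpent-4-en-1-yl]-3,4,8,8-tetramethyl-1,2,3,4,5,6,7,8-octahydronaphthalene-1,2-diol
Conditions: Bu4NF (3 equiv), THF, rt to 45 °C
Reagents that add atoms: none
Why: Fluoride-mediated desilylation frees both ring hydroxyls under non-acidic conditions that the tertiary allylic alcohol tolerates.

**Step 22**
Reactants: 31 (1S,2R,3S,4R)-4-[(3S)-3-hydroxy-3-methylpent-4-en-1-yl]-3,4,8,8-tetramethyl-1,2,3,4,5,6,7,8-octahydronaphthalene-1,2-diol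
Product: 32 (1S,2R,3S,4R)-1-hydroxy-4-[(3S)-3-hydroxy-3-methylpent-4-en-1-yl]-3,4,8,8-tetramethyl-1,2,3,4,5,6,7,8-octahydronaphthalen-2-yl acetate (CNP0126002.2)
Conditions: Ac2O (1.1 equiv), pyridine, CH2Cl2, 0 °C
Reagents that add atoms: acetic anhydride CC(=O)OC(C)=O
Why: Acylation is selective for the equatorial C7–OH, because the C6–OH is pseudoaxial and shielded by the C4 gem-dimethyl group and the C13–OH is tertiary.

**Compound list**
1 | propane-1,3-diol | OCCCO | starting material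
2 | 3-[(4-methoxybenzyl)oxy]propan-1-ol | COc1ccc(COCCCO)cc1 | intermediate
3 | 3-[(4-methoxybenzyl)oxy]propanal | COc1ccc(COCCC=O)cc1 | intermediate
4 | cyclohex-2-en-1-one | O=C1C=CCCC1 | starting material
5 | methylzinc (3R)-3-methylcyclohex-1-en-1-olate | C[Zn]OC1=C[C@H](C)CCC1 | intermediate (not isolated)
6 | (2R,3R)-2-{1-hydroxy-3-[(4-methoxybenzyl)oxy]propyl}-3-methylcyclohexan-1-one, both carbinol epimers | COc1ccc(COCCC(O)[C@@H]2C(=O)CCC[C@H]2C)cc1 | intermediate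
7 | 1-[(1R,2R)-2-methyl-6-oxocyclohexyl]-3-[(4-methoxybenzyl)oxy]propyl methanesulfonate | COc1ccc(COCCC(OS(C)(=O)=O)[C@@H]2C(=O)CCC[C@H]2C)cc1 | intermediate (not isolated)
8 | (2E,3R)-2-{3-[(4-methoxybenzyl)oxy]propylidene}-3-methylcyclohexan-1-one | COc1ccc(COCC/C=C2/C(=O)CCC[C@H]2C)cc1 | intermediate
9 | lithium (3R)-2-{3-[(4-methoxybenzyl)oxy]propyl}-3-methylcyclohex-1-en-1-olate | COc1ccc(COCCCC2=C(O[Li])CCC[C@H]2C)cc1 | intermediate (not isolated)
10 | (2R,3R)-2-{3-[(4-methoxybenzyl)oxy]propyl}-2,3-dimethylcyclohexan-1-one | COc1ccc(COCCC[C@@]2(C)C(=O)CCC[C@H]2C)cc1 | intermediate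
11 | lithium (5R,6R)-6-{3-[(4-methoxybenzyl)oxy]propyl}-5,6-dimethylcyclohex-1-en-1-olate | COc1ccc(COCCC[C@@]2(C)C(O[Li])=CCC[C@H]2C)cc1 | intermediate (not isolated)
12 | (2R,3R)-6-(2-hydroxypropan-2-yl)-2-{3-[(4-methoxybenzyl)oxy]propyl}-2,3-dimethylcyclohexan-1-one, both C6 epimers | COc1ccc(COCCC[C@@]2(C)C(=O)C(C(C)(C)O)CC[C@H]2C)cc1 | intermediate
13 | 2-[(3R,4R)-3-{3-[(4-methoxybenzyl)oxy]propyl}-3,4-dimethyl-2-oxocyclohexyl]propan-2-yl methanesulfonate | COc1ccc(COCCC[C@@]2(C)C(=O)C(C(C)(C)OS(C)(=O)=O)CC[C@H]2C)cc1 | intermediate (not isolated)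
14 | (2R,3R)-2-{3-[(4-methoxybenzyl)oxy]propyl}-2,3-dimethyl-6-(propan-2-ylidene)cyclohexan-1-one | COc1ccc(COCCC[C@@]2(C)C(=O)C(=C(C)C)CC[C@H]2C)cc1 | intermediate
15 | {[(5R,6R)-6-{3-[(4-methoxybenzyl)oxy]propyl}-5,6-dimethyl-2-(2-methylpent-4-en-2-yl)cyclohex-1-en-1-yl]oxy}(trimethyl)silane | COc1ccc(COCCC[C@@]2(C)C(O[Si](C)(C)C)=C(C(C)(C)CC=C)CC[C@H]2C)cc1 | intermediate
16 | (5R,6R)-6-{3-[(4-methoxybenzyl)oxy]propyl}-5,6-dimethyl-2-(2-methylpent-4-en-2-yl)cyclohex-2-en-1-one | COc1ccc(COCCC[C@@]2(C)C(=O)C(C(C)(C)CC=C)=CC[C@H]2C)cc1 | intermediate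
17 | potassium (5R,6R)-6-{3-[(4-methoxybenzyl)oxy]propyl}-5,6-dimethyl-2-(2-methylpent-4-en-2-yl)cyclohexa-1,3-dien-1-olate | COc1ccc(COCCC[C@@]2(C)C(O[K])=C(C(C)(C)CC=C)C=C[C@H]2C)cc1 | intermediate (not isolated)
18 | (5R,6R)-6-{3-[(4-methoxybenzyl)oxy]propyl}-5,6-dimethyl-2-(2-methylpent-4-en-2-yl)cyclohexa-1,3-dien-1-yl trifluoromethanesulfonate | COc1ccc(COCCC[C@@]2(C)C(OS(=O)(=O)C(F)(F)F)=C(C(C)(C)CC=C)C=C[C@H]2C)cc1 | intermediate
19 | (5R,6R)-2-[5-(9-borabicyclo[3.3.1]nonan-9-yl)-2-methylpentan-2-yl]-6-{3-[(4-methoxybenzyl)oxy]propyl}-5,6-dimethylcyclohexa-1,3-dien-1-yl trifluoromethanesulfonate | COc1ccc(COCCC[C@@]2(C)C(OS(=O)(=O)C(F)(F)F)=C(C(C)(C)CCCB3C4CCCC3CCC4)C=C[C@H]2C)cc1 | intermediate (not isolated)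
20 | (1R,2R)-1-{3-[(4-methoxybenzyl)oxy]propyl}-1,2,5,5-tetramethyl-1,2,5,6,7,8-hexahydronaphthalene | COc1ccc(COCCC[C@@]2(C)C3=C(C=C[C@H]2C)C(C)(C)CCC3)cc1 | intermediate
21 | (1S,2R,3S,4R)-4-{3-[(4-methoxybenzyl)oxy]propyl}-3,4,8,8-tetramethyl-1,2,3,4,5,6,7,8-octahydronaphthalene-1,2-diol | COc1ccc(COCCC[C@@]2(C)C3=C([C@H](O)[C@H](O)[C@H]2C)C(C)(C)CCC3)cc1 | intermediate
22 | (1S,2R,3S,4R)-1,2-bis[(tert-butyldimethylsilyl)oxy]-4-{3-[(4-methoxybenzyl)oxy]propyl}-3,4,8,8-tetramethyl-1,2,3,4,5,6,7,8-octahydronaphthalene | COc1ccc(COCCC[C@@]2(C)C3=C([C@H](O[Si](C)(C)C(C)(C)C)[C@H](O[Si](C)(C)C(C)(C)C)[C@H]2C)C(C)(C)CCC3)cc1 | intermediate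
23 | 3-{(1R,2S,3R,4S)-3,4-bis[(tert-butyldimethylsilyl)oxy]-1,2,5,5-tetramethyl-1,2,3,4,5,6,7,8-octahydronaphthalen-1-yl}propan-1-ol | OCCC[C@@]1(C)C2=C([C@H](O[Si](C)(C)C(C)(C)C)[C@H](O[Si](C)(C)C(C)(C)C)[C@H]1C)C(C)(C)CCC2 | intermediate
24 | 3-{(1R,2S,3R,4S)-3,4-bis[(tert-butyldimethylsilyl)oxy]-1,2,5,5-tetramethyl-1,2,3,4,5,6,7,8-octahydronaphthalen-1-yl}propanal | O=CCC[C@@]1(C)C2=C([C@H](O[Si](C)(C)C(C)(C)C)[C@H](O[Si](C)(C)C(C)(C)C)[C@H]1C)C(C)(C)CCC2 | intermediate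
25 | (1S,2R,3S,4R)-4-(but-3-yn-1-yl)-1,2-bis[(tert-butyldimethylsilyl)oxy]-3,4,8,8-tetramethyl-1,2,3,4,5,6,7,8-octahydronaphthalene | C#CCC[C@@]1(C)C2=C([C@H](O[Si](C)(C)C(C)(C)C)[C@H](O[Si](C)(C)C(C)(C)C)[C@H]1C)C(C)(C)CCC2 | intermediate
26 | [(1E)-4-{(1R,2S,3R,4S)-3,4-bis[(tert-butyldimethylsilyl)oxy]-1,2,5,5-tetramethyl-1,2,3,4,5,6,7,8-octahydronaphthalen-1-yl}-2-methylbut-1-en-1-yl](dimethyl)alane | C[Al](C)/C=C(\C)CC[C@@]1(C)C2=C([C@H](O[Si](C)(C)C(C)(C)C)[C@H](O[Si](C)(C)C(C)(C)C)[C@H]1C)C(C)(C)CCC2 | intermediate (not isolated)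
27 | (2E)-5-{(1R,2S,3R,4S)-3,4-bis[(tert-butyldimethylsilyl)oxy]-1,2,5,5-tetramethyl-1,2,3,4,5,6,7,8-octahydronaphthalen-1-yl}-3-methylpent-2-en-1-ol | OC/C=C(\C)CC[C@@]1(C)C2=C([C@H](O[Si](C)(C)C(C)(C)C)[C@H](O[Si](C)(C)C(C)(C)C)[C@H]1C)C(C)(C)CCC2 | intermediate
28 | [(2S,3S)-3-(2-{(1R,2S,3R,4S)-3,4-bis[(tert-butyldimethylsilyl)oxy]-1,2,5,5-tetramethyl-1,2,3,4,5,6,7,8-octahydronaphthalen-1-yl}ethyl)-3-methyloxiran-2-yl]methanol | OC[C@@H]1O[C@@]1(C)CC[C@@]2(C)C3=C([C@H](O[Si](C)(C)C(C)(C)C)[C@H](O[Si](C)(C)C(C)(C)C)[C@H]2C)C(C)(C)CCC3 | intermediate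
29 | (2R,3S)-3-(2-{(1R,2S,3R,4S)-3,4-bis[(tert-butyldimethylsilyl)oxy]-1,2,5,5-tetramethyl-1,2,3,4,5,6,7,8-octahydronaphthalen-1-yl}ethyl)-2-(iodomethyl)-3-methyloxirane | IC[C@@H]1O[C@@]1(C)CC[C@@]2(C)C3=C([C@H](O[Si](C)(C)C(C)(C)C)[C@H](O[Si](C)(C)C(C)(C)C)[C@H]2C)C(C)(C)CCC3 | intermediate
30 | (3S)-5-{(1R,2S,3R,4S)-3,4-bis[(tert-butyldimethylsilyl)oxy]-1,2,5,5-tetramethyl-1,2,3,4,5,6,7,8-octahydronaphthalen-1-yl}-3-methylpent-1-en-3-ol | C=C[C@@](C)(O)CC[C@@]1(C)C2=C([C@H](O[Si](C)(C)C(C)(C)C)[C@H](O[Si](C)(C)C(C)(C)C)[C@H]1C)C(C)(C)CCC2 | intermediate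
31 | (1S,2R,3S,4R)-4-[(3S)-3-hydroxy-3-methylpent-4-en-1-yl]-3,4,8,8-tetramethyl-1,2,3,4,5,6,7,8-octahydronaphthalene-1,2-diol | C=C[C@@](C)(O)CC[C@@]1(C)C2=C([C@H](O)[C@H](O)[C@H]1C)C(C)(C)CCC2 | intermediate
32 | (1S,2R,3S,4R)-1-hydroxy-4-[(3S)-3-hydroxy-3-methylpent-4-en-1-yl]-3,4,8,8-tetramethyl-1,2,3,4,5,6,7,8-octahydronaphthalen-2-yl acetate (CNP0126002.2) | C=C[C@@](C)(O)CC[C@@]1(C)C2=C([C@H](O)[C@H](OC(C)=O)[C@H]1C)C(C)(C)CCC2 | target

**Totals**
Total step count: 22. Longest linear sequence: 22 steps (1 to 32); 20 steps counted from cyclohex-2-en-1-one.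

**Steps most likely to fail, with fallbacks**

Step 5 (1,2- instead of 1,4-reduction, or sluggish methylation of the borane-bound enolate). The fallback sets out from enone 8. Rhodium-catalysed 1,4-hydrosilylation (Et3SiH, RhCl(PPh3)3 1 mol %, THF, 50 °C) gives the isolable, regiodefined triethyl{[(3R)-2-{3-[(4-methoxybenzyl)oxy]propyl}-3-methylcyclohex-1-en-1-yl]oxy}silane F1. MeLi in THF at 0 °C cleaves it to the borane-free lithium enolate 9, and MeI/DMPU then methylates anti to the C8 methyl, coming back to the route at ketone 10.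

Step 8 (allylcopper may add 1,2 or fail at the fully substituted β-carbon). The fallback sets out from isopropylidene ketone 14. CH2=CHCH2MgBr in THF at −78 °C adds deliberately 1,2 to give the tertiary dienol (2R,3R)-2-{3-[(4-methoxybenzyl)oxy]propyl}-2,3-dimethyl-6-(propan-2-ylidene)-1-(prop-2-en-1-yl)cyclohexan-1-ol F2 (C1 epimers, both usable). KH with 18-crown-6 in THF at rt triggers the anionic oxy-Cope rearrangement, which moves the allyl group to C4 and gives potassium (5R,6R)-6-{3-[(4-methoxybenzyl)oxy]propyl}-5,6-dimethyl-2-(2-methylpent-4-en-2-yl)cyclohex-1-en-1-olate F3. Me3SiCl silylates F3 in the same flask, coming back to the route at silyl enol ether 15.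

Step 11 (the hindered tetrasubstituted triflate may resist coupling, or the alkylpalladium may undergo β-hydride elimination). The fallback sets out from enone 16 and closes ring A at the carbonyl carbon instead.
- Disiamylborane in THF at 0 °C gives the alkylborane (5R,6R)-2-{5-[bis(3-methylbutan-2-yl)boranyl]-2-methylpentan-2-yl}-6-{3-[(4-methoxybenzyl)oxy]propyl}-5,6-dimethylcyclohex-2-en-1-one F4, which NaBO3·4H2O oxidises to (5R,6R)-2-(5-hydroxy-2-methylpentan-2-yl)-6-{3-[(4-methoxybenzyl)oxy]propyl}-5,6-dimethylcyclohex-2-en-1-one F5.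
- PPh3/I2/imidazole gives (5R,6R)-2-(5-iodo-2-methylpentan-2-yl)-6-{3-[(4-methoxybenzyl)oxy]propyl}-5,6-dimethylcyclohex-2-en-1-one F6.
- t-BuLi (2.2 equiv, Et2O/pentane, −78 °C) effects iodine–lithium exchange and 6-exo addition to the C10 carbonyl, giving (1R,2R)-1-{3-[(4-methoxybenzyl)oxy]propyl}-1,2,5,5-tetramethyl-1,2,3,5,6,7,8,8a-octahydronaphthalen-8a-ol F7 (8a epimers).
- Pyridinium chlorochromate, C5H5NH[CrO3Cl], in CH2Cl2 effects oxidative 1,3-transposition to (3R,4R)-4-{3-[(4-methoxybenzyl)oxy]propyl}-3,4,8,8-tetramethyl-3,4,5,6,7,8-hexahydronaphthalen-1(2H)-one F8.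
- KN(SiMe3)2 at −78 °C gives potassium (3R,4R)-4-{3-[(4-methoxybenzyl)oxy]propyl}-3,4,8,8-tetramethyl-3,4,5,6,7,8-hexahydronaphthalen-1-olate F9, and PhNTf2 converts it into (3R,4R)-4-{3-[(4-methoxybenzyl)oxy]propyl}-3,4,8,8-tetramethyl-3,4,5,6,7,8-hexahydronaphthalen-1-yl trifluoromethanesulfonate F10.
- Pd(OAc)2/PPh3 with HCO2H and Bu3N in DMF at 60 °C reduces the triflate, coming back to the route at diene 20.

**Further compounds**
F1 | step 5 | triethyl{[(3R)-2-{3-[(4-methoxybenzyl)oxy]propyl}-3-methylcyclohex-1-en-1-yl]oxy}silane | COc1ccc(COCCCC2=C(O[Si](CC)(CC)CC)CCC[C@H]2C)cc1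
F2 | step 8 | (2R,3R)-2-{3-[(4-methoxybenzyl)oxy]propyl}-2,3-dimethyl-6-(propan-2-ylidene)-1-(prop-2-en-1-yl)cyclohexan-1-ol | COc1ccc(COCCC[C@@]2(C)C(O)(CC=C)C(=C(C)C)CC[C@H]2C)cc1
F3 | step 8 | potassium (5R,6R)-6-{3-[(4-methoxybenzyl)oxy]propyl}-5,6-dimethyl-2-(2-methylpent-4-en-2-yl)cyclohex-1-en-1-olate | COc1ccc(COCCC[C@@]2(C)C(O[K])=C(C(C)(C)CC=C)CC[C@H]2C)cc1
F4 | step 11 | (5R,6R)-2-{5-[bis(3-methylbutan-2-yl)boranyl]-2-methylpentan-2-yl}-6-{3-[(4-methoxybenzyl)oxy]propyl}-5,6-dimethylcyclohex-2-en-1-one | COc1ccc(COCCC[C@@]2(C)C(=O)C(C(C)(C)CCCB(C(C)C(C)C)C(C)C(C)C)=CC[C@H]2C)cc1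
F5 | step 11 | (5R,6R)-2-(5-hydroxy-2-methylpentan-2-yl)-6-{3-[(4-methoxybenzyl)oxy]propyl}-5,6-dimethylcyclohex-2-en-1-one | COc1ccc(COCCC[C@@]2(C)C(=O)C(C(C)(C)CCCO)=CC[C@H]2C)cc1
F6 | step 11 | (5R,6R)-2-(5-iodo-2-methylpentan-2-yl)-6-{3-[(4-methoxybenzyl)oxy]propyl}-5,6-dimethylcyclohex-2-en-1-one | COc1ccc(COCCC[C@@]2(C)C(=O)C(C(C)(C)CCCI)=CC[C@H]2C)cc1
F7 | step 11 | (1R,2R)-1-{3-[(4-methoxybenzyl)oxy]propyl}-1,2,5,5-tetramethyl-1,2,3,5,6,7,8,8a-octahydronaphthalen-8a-ol | COc1ccc(COCCC[C@@]2(C)C3(O)CCCC(C)(C)C3=CC[C@H]2C)cc1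
F8 | step 11 | (3R,4R)-4-{3-[(4-methoxybenzyl)oxy]propyl}-3,4,8,8-tetramethyl-3,4,5,6,7,8-hexahydronaphthalen-1(2H)-one | COc1ccc(COCCC[C@@]2(C)C3=C(C(=O)C[C@H]2C)C(C)(C)CCC3)cc1
F9 | step 11 | potassium (3R,4R)-4-{3-[(4-methoxybenzyl)oxy]propyl}-3,4,8,8-tetramethyl-3,4,5,6,7,8-hexahydronaphthalen-1-olate | COc1ccc(COCCC[C@@]2(C)C3=C(C(O[K])=C[C@H]2C)C(C)(C)CCC3)cc1
F10 | step 11 | (3R,4R)-4-{3-[(4-methoxybenzyl)oxy]propyl}-3,4,8,8-tetramethyl-3,4,5,6,7,8-hexahydronaphthalen-1-yl trifluoromethanesulfonate | COc1ccc(COCCC[C@@]2(C)C3=C(C(OS(=O)(=O)C(F)(F)F)=C[C@H]2C)C(C)(C)CCC3)cc1
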